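**Plan**

1. Retrosynthesis: the hemiketal bond O7'–C3 is opened to a chromane-3,4-dione, the C4 carbonyl oxygen is removed, and C4 is then excised by cutting C3–C4 and C4–C4a. This works because the chromanone ring O1–C2–C3–C4–C4a–C8a is a benzofuran-3(2H)-one plus one carbon, C4, lying between a ketone carbon and an electron-rich aryl carbon; in the smaller ring the fully substituted C2 (O1, 4-hydroxyphenyl, C8') is an acetal-level carbon next to a ketone.
2. The 2,2-diarylbenzofuranone is cut at C2–C8' into a 2-aryl-2-hydroxybenzofuran-3-one (from phloroglucinol and 4-hydroxyphenylacetic acid) and 3,5,4'-tri-O-benzylkaempferol (from kaempferol).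
3. Forward order: furanone ring (step 3), C2–C8' bond (step 9), six-membered ring by one-carbon insertion (step 12), C4 oxidation (step 13), dihydrofuran hemiketal ring on debenzylation (step 14).
4. Stereochemistry: C2 is formed racemic in step 9 and the R enantiomer is taken by resolution on a chiral phase (step 10); it is quaternary and not touched afterwards. C3 (S) follows from C2 because the five-membered hemiketal can only close cis-fused.

Key step: step 12

Assumption: unprimed locants refer to the chromanone (or its benzofuranone precursor) and primed locants to the kaempferol unit; rotamers about the hindered C2–C8' bond are taken to interconvert and to converge once the dihydrofuran ring is closed.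

**Route**

Step 1
Reactants: 1 phloroglucinol; 2 4-hydroxyphenylacetic acid
Product: 3 2-(4-hydroxyphenyl)-1-(2,4,6-trihydroxyphenyl)ethan-1-one
Conditions: BF3·OEt2 (neat), 85 °C; aq. NaOAc work-up
Reagents that add atoms: none
Why: Friedel–Crafts (Hoesch-type) C-acylation of the symmetric triol by the BF3-activated arylacetic acid is the standard entry to polyhydroxydeoxybenzoins and can give only one regioisomer.

Step 2
Reactants: 3 2-(4-hydroxyphenyl)-1-(2,4,6-trihydroxyphenyl)ethan-1-one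
Product: 4 1-[2,4-bis(benzyloxy)-6-hydroxyphenyl]-2-[4-(benzyloxy)phenyl]ethan-1-one
Conditions: BnBr (3.1 equiv), K2CO3, DMF, 0 °C to rt
Reagents that add atoms: benzyl bromide, BrCc1ccccc1
Why: Williamson etherification with a weak base should alkylate the three free phenols while the hydroxyl chelated to the ketone stays unreacted.

Step 3
Reactants: 4 1-[2,4-bis(benzyloxy)-6-hydroxyphenyl]-2-[4-(benzyloxy)phenyl]ethan-1-one
Product: 6 rac-4,6-bis(benzyloxy)-2-[4-(benzyloxy)phenyl]-2-hydroxybenzofuran-3(2H)-one, via open 1,2-diketone 5 (not isolated)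
Conditions: SeO2, 1,4-dioxane/H2O (20:1), 90 °C
Reagents that add atoms: selenium dioxide, O=[Se]=O
Why: Riley oxidation converts the deoxybenzoin methylene into the 1,2-diketone 5, whose ortho-phenol adds to the distal aryl ketone to give the five-membered cyclic hemiketal 6 (ring and chain forms would ionise to the same cation in step 9).

Step 4
Reactants: 7 kaempferol
Product: 8 kaempferol 3,5,7,4'-tetraacetate
Conditions: Ac2O, pyridine, DMAP (cat.), 60 °C
Reagents that add atoms: acetic anhydride, CC(=O)OC(C)=O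
Why: Exhaustive O-acylation under nucleophilic catalysis esterifies all four hydroxyls, including the chelated 5-OH on warming.

Step 5
Reactants: 8 kaempferol 3,5,7,4'-tetraacetate
Product: 9 3,5,4'-tri-O-acetylkaempferol (7-OH free)
Conditions: PhSH, imidazole (cat.), NMP, 0 °C
Reagents that add atoms: none
Why: Chemoselective thiolysis of aryl acetates is known for flavonoid peracetates, where the 7-O-acetyl group, para to the pyrone carbonyl, is the most electrophilic ester and is the only one transferred to thiophenolate at 0 °C.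

Step 6
Reactants: 9 3,5,4'-tri-O-acetylkaempferol
Product: 10 3,5,4'-tri-O-acetyl-7-O-(methoxymethyl)kaempferol
Conditions: MOMCl, i-Pr2NEt, CH2Cl2, 0 °C to rt
Reagents that add atoms: chloromethyl methyl ether, COCCl
Why: O-alkylation of the acidic 7-phenol with a chloromethyl ether and a hindered amine base forms the acetal without disturbing the aryl acetates.

Step 7
Reactants: 10 3,5,4'-tri-O-acetyl-7-O-(methoxymethyl)kaempferol
Product: 12 3,5,4'-tri-O-benzyl-7-O-(methoxymethyl)kaempferol, via 7-O-(methoxymethyl)kaempferol 11 (not isolated)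
Conditions: K2CO3, MeOH/THF, rt; then BnBr, K2CO3, n-Bu4NI (cat.), DMF, 70 °C, argon
Reagents that add atoms: benzyl bromide, BrCc1ccccc1
Why: Zemplén-type transesterification frees the three phenols as 11 and Williamson benzylation in DMF then caps them, the acetal at O7 being inert to base.

Step 8
Reactants: 12 3,5,4'-tri-O-benzyl-7-O-(methoxymethyl)kaempferol
Product: 13 3,5,4'-tri-O-benzylkaempferol (7-OH free)
Conditions: HCl (2 M in MeOH)/THF, 45 °C
Reagents that add atoms: none
Why: Acid-catalysed acetal exchange with methanol removes the methoxymethyl group, and benzyl aryl ethers are stable to dilute acid at this temperature.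

Step 9
Reactants: 6 rac-4,6-bis(benzyloxy)-2-[4-(benzyloxy)phenyl]-2-hydroxybenzofuran-3(2H)-one; 13 3,5,4'-tri-O-benzylkaempferol (1.5 equiv)
Product: 14 rac-4,6-bis(benzyloxy)-2-[4-(benzyloxy)phenyl]-2-{3,5-bis(benzyloxy)-2-[4-(benzyloxy)phenyl]-7-hydroxy-4-oxo-4H-chromen-8-yl}benzofuran-3(2H)-one
Conditions: p-TsOH·H2O (10 mol %), (CF3)2CHOH/CH2Cl2 (1:3), 0 °C to rt
Reagents that add atoms: none
Why: In this dehydrative Friedel–Crafts alkylation the acid ionises the hemiketal to a 2-aryl-3-oxobenzofuranylium (oxocarbenium) ion, O-alkylation of the phenol is reversible, and C-alkylation should occur at C8' ortho to the free 7'-OH (the most nucleophilic site of 7-hydroxychromones, whereas C6' is flanked by the 5'-benzyloxy group), which creates C2 as a racemate.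

Step 10
Reactants: 14 racemic C2–C8' coupled phenol
Product: 15 (2R)-enantiomer of 14
Conditions: preparative HPLC, amylose tris(3,5-dimethylphenylcarbamate) stationary phase, n-hexane/i-PrOH
Reagents that add atoms: none
Why: Chromatographic resolution of enantiomers on a polysaccharide chiral stationary phase is generally effective for aryl-rich ketones, C2 is fully substituted and has no pathway to racemise, and the R enantiomer is to be assigned by X-ray or ECD analysis before it is carried on.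

Step 11
Reactants: 15 (2R)-phenol
Product: 16 (2R)-4,6-bis(benzyloxy)-2-[4-(benzyloxy)phenyl]-2-{3,5,7-tris(benzyloxy)-2-[4-(benzyloxy)phenyl]-4-oxo-4H-chromen-8-yl}benzofuran-3(2H)-one
Conditions: BnBr, K2CO3, n-Bu4NI (cat.), DMF, 60 °C
Reagents that add atoms: benzyl bromide, BrCc1ccccc1
Why: Williamson etherification of the hindered 7'-phenoxide in a polar aprotic solvent masks the last acidic proton, which would otherwise be methylated in the diazoalkane step.

Step 12
Reactants: 16 (2R)-heptabenzyl 2,2-diarylbenzofuran-3-one; 17 trimethylsilyldiazomethane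
Product: 19 (2R)-5,7-bis(benzyloxy)-2-[4-(benzyloxy)phenyl]-2-{3,5,7-tris(benzyloxy)-2-[4-(benzyloxy)phenyl]-4-oxo-4H-chromen-8-yl}chroman-3-one, via 4-trimethylsilyl chroman-3-one 18 (not isolated)
Conditions: TMSCHN2 (3 equiv), BF3·OEt2 (3 equiv), CH2Cl2, −78 to −20 °C; then 1 M HCl/THF, rt
Reagents that add atoms: trimethylsilyldiazomethane (17), C[Si](C)(C)C=[N+]=[N-]
Why: BF3 coordination renders the strained furanone carbonyl C3 electrophilic, the diazo carbon of 17 adds to it, and the β-oxido diazonium ion so formed expels N2 while the antiperiplanar aryl carbon C3a (C4a of the product) shifts onto the new carbon, which thereby becomes C4 with bonds to C3 and C4a; acid work-up replaces silicon of 18 by hydrogen. The closest known reaction type is the Lewis-acid-promoted Tiffeneau–Demjanov-type one-carbon homologation of benzo-fused cyclic ketones (indanones, isatins, chroman-4-ones) with trimethylsilyldiazomethane. The six-membered ring O1–C2–C3–C4–C4a–C8a arises by enlargement of the five-membered ring through this 1,2-shift and not by a cyclisation, so no Baldwin mode applies. No lasting stereocentre is formed (C4 of 18 ends as CH2), and C2, fully substituted and outside the migration, keeps its R configuration. The step needs aryl rather than C2 migration and a single insertion: the 2,4,6-trioxygenated aryl carbon should migrate through a phenonium-like transition state more readily than the oxygen-bearing diaryl carbon, the bulky α-silyl ketone resists a second addition, and the flavone carbonyl is a vinylogous ester inert to the diazoalkane. The regioisomeric chroman-4-one that C2 migration would give is no dead end, since step 13 would oxidise its C3 methylene to the same 3,4-dione.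

Step 13
Reactants: 19 (2R)-heptabenzyl chroman-3-one
Product: 20 (2R)-5,7-bis(benzyloxy)-2-[4-(benzyloxy)phenyl]-2-{3,5,7-tris(benzyloxy)-2-[4-(benzyloxy)phenyl]-4-oxo-4H-chromen-8-yl}chromane-3,4-dione
Conditions: SeO2, 1,4-dioxane/H2O (20:1), 80 °C
Reagents that add atoms: selenium dioxide, O=[Se]=O
Why: Riley oxidation should convert the C4 methylene, which is benzylic to an electron-rich ring, alpha to the C3 ketone and the only enolisable position, into the second carbonyl of the 1,2-diketone (possibly handled as its C3 hydrate).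

Step 14
Reactants: 20 (2R)-heptabenzyl chromane-3,4-dione
Product: 22 target CNP0314633.1, (2R,3S)-3,5,7-trihydroxy-2-(4-hydroxyphenyl)chroman-4-one with C2 bonded to C8' and the hemiketal carbon C3 bonded to O7' of a kaempferol unit (cis-fused dihydrofuran), via open heptaphenol 3,4-dione 21 (not isolated)
Conditions: H2 (1 atm), Pd/C (10 %), THF/EtOAc, rt
Reagents that add atoms: none
Why: Catalytic hydrogenolysis cleaves all seven benzyl aryl ethers, and the freed 7'-OH adds to the highly electrophilic C3 ketone of 21 in a 5-exo-trig hemiketalisation that can only give the cis-fused dihydrofuran, so C3 (S) is dictated by C2 (R).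

**Compound list**

1 | phloroglucinol (benzene-1,3,5-triol) | Oc1cc(O)cc(O)c1 | starting material
2 | 4-hydroxyphenylacetic acid | O=C(O)Cc1ccc(O)cc1 | starting material
3 | 2-(4-hydroxyphenyl)-1-(2,4,6-trihydroxyphenyl)ethan-1-one | O=C(Cc1ccc(O)cc1)c1c(O)cc(O)cc1O | intermediate
4 | 1-[2,4-bis(benzyloxy)-6-hydroxyphenyl]-2-[4-(benzyloxy)phenyl]ethan-1-one | O=C(Cc1ccc(OCc6ccccc6)cc1)c1c(O)cc(OCc6ccccc6)cc1OCc6ccccc6 | intermediate
5 | 1-[2,4-bis(benzyloxy)-6-hydroxyphenyl]-2-[4-(benzyloxy)phenyl]ethane-1,2-dione (open 1,2-diketone, not isolated) | O=C(C(=O)c1ccc(OCc6ccccc6)cc1)c1c(O)cc(OCc6ccccc6)cc1OCc6ccccc6 | intermediate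
6 | rac-4,6-bis(benzyloxy)-2-[4-(benzyloxy)phenyl]-2-hydroxybenzofuran-3(2H)-one | O=C1c2c(OCc6ccccc6)cc(OCc6ccccc6)cc2OC1(O)c1ccc(OCc6ccccc6)cc1 | intermediate
7 | kaempferol, 3,5,7-trihydroxy-2-(4-hydroxyphenyl)-4H-chromen-4-one | O=c1c(O)c(-c2ccc(O)cc2)oc2cc(O)cc(O)c12 | starting material
8 | kaempferol 3,5,7,4'-tetraacetate | O=c1c(OC(C)=O)c(-c2ccc(OC(C)=O)cc2)oc2cc(OC(C)=O)cc(OC(C)=O)c12 | intermediate
9 | 3,5,4'-tri-O-acetylkaempferol (7-OH free) | O=c1c(OC(C)=O)c(-c2ccc(OC(C)=O)cc2)oc2cc(O)cc(OC(C)=O)c12 | intermediate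
10 | 3,5,4'-tri-O-acetyl-7-O-(methoxymethyl)kaempferol | O=c1c(OC(C)=O)c(-c2ccc(OC(C)=O)cc2)oc2cc(OCOC)cc(OC(C)=O)c12 | intermediate
11 | 7-O-(methoxymethyl)kaempferol (not isolated) | O=c1c(O)c(-c2ccc(O)cc2)oc2cc(OCOC)cc(O)c12 | intermediate
12 | 3,5,4'-tri-O-benzyl-7-O-(methoxymethyl)kaempferol | O=c1c(OCc6ccccc6)c(-c2ccc(OCc6ccccc6)cc2)oc2cc(OCOC)cc(OCc6ccccc6)c12 | intermediate
13 | 3,5,4'-tri-O-benzylkaempferol, 3,5-bis(benzyloxy)-2-[4-(benzyloxy)phenyl]-7-hydroxy-4H-chromen-4-one | O=c1c(OCc6ccccc6)c(-c2ccc(OCc6ccccc6)cc2)oc2cc(O)cc(OCc6ccccc6)c12 | intermediate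
14 | rac-4,6-bis(benzyloxy)-2-[4-(benzyloxy)phenyl]-2-{3,5-bis(benzyloxy)-2-[4-(benzyloxy)phenyl]-7-hydroxy-4-oxo-4H-chromen-8-yl}benzofuran-3(2H)-one | O=C1c2c(OCc6ccccc6)cc(OCc6ccccc6)cc2OC1(c3ccc(OCc6ccccc6)cc3)c3c(O)cc(OCc6ccccc6)c4c(=O)c(OCc6ccccc6)c(-c5ccc(OCc6ccccc6)cc5)oc34 | intermediate
15 | (2R)-enantiomer of 14 | O=C1c2c(OCc6ccccc6)cc(OCc6ccccc6)cc2O[C@]1(c3ccc(OCc6ccccc6)cc3)c3c(O)cc(OCc6ccccc6)c4c(=O)c(OCc6ccccc6)c(-c5ccc(OCc6ccccc6)cc5)oc34 | intermediate
16 | (2R)-4,6-bis(benzyloxy)-2-[4-(benzyloxy)phenyl]-2-{3,5,7-tris(benzyloxy)-2-[4-(benzyloxy)phenyl]-4-oxo-4H-chromen-8-yl}benzofuran-3(2H)-one | O=C1c2c(OCc6ccccc6)cc(OCc6ccccc6)cc2O[C@]1(c3ccc(OCc6ccccc6)cc3)c3c(OCc6ccccc6)cc(OCc6ccccc6)c4c(=O)c(OCc6ccccc6)c(-c5ccc(OCc6ccccc6)cc5)oc34 | intermediate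
17 | trimethylsilyldiazomethane | C[Si](C)(C)C=[N+]=[N-] | starting material
18 | (2R)-5,7-bis(benzyloxy)-2-[4-(benzyloxy)phenyl]-2-{3,5,7-tris(benzyloxy)-2-[4-(benzyloxy)phenyl]-4-oxo-4H-chromen-8-yl}-4-(trimethylsilyl)chroman-3-one (C4 epimers, not isolated) | O=C1C([Si](C)(C)C)c2c(OCc6ccccc6)cc(OCc6ccccc6)cc2O[C@]1(c3ccc(OCc6ccccc6)cc3)c3c(OCc6ccccc6)cc(OCc6ccccc6)c4c(=O)c(OCc6ccccc6)c(-c5ccc(OCc6ccccc6)cc5)oc34 | intermediate
19 | (2R)-5,7-bis(benzyloxy)-2-[4-(benzyloxy)phenyl]-2-{3,5,7-tris(benzyloxy)-2-[4-(benzyloxy)phenyl]-4-oxo-4H-chromen-8-yl}chroman-3-one | O=C1Cc2c(OCc6ccccc6)cc(OCc6ccccc6)cc2O[C@]1(c3ccc(OCc6ccccc6)cc3)c3c(OCc6ccccc6)cc(OCc6ccccc6)c4c(=O)c(OCc6ccccc6)c(-c5ccc(OCc6ccccc6)cc5)oc34 | intermediate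
20 | (2R)-5,7-bis(benzyloxy)-2-[4-(benzyloxy)phenyl]-2-{3,5,7-tris(benzyloxy)-2-[4-(benzyloxy)phenyl]-4-oxo-4H-chromen-8-yl}chromane-3,4-dione | O=C1C(=O)c2c(OCc6ccccc6)cc(OCc6ccccc6)cc2O[C@]1(c3ccc(OCc6ccccc6)cc3)c3c(OCc6ccccc6)cc(OCc6ccccc6)c4c(=O)c(OCc6ccccc6)c(-c5ccc(OCc6ccccc6)cc5)oc34 | intermediate
21 | (2R)-5,7-dihydroxy-2-(4-hydroxyphenyl)-2-[3,5,7-trihydroxy-2-(4-hydroxyphenyl)-4-oxo-4H-chromen-8-yl]chromane-3,4-dione (not isolated) | O=C1C(=O)c2c(O)cc(O)cc2O[C@]1(c3ccc(O)cc3)c3c(O)cc(O)c4c(=O)c(O)c(-c5ccc(O)cc5)oc34 | intermediate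
22 | CNP0314633.1, (2R,3S)-3,5,7-trihydroxy-2-(4-hydroxyphenyl)chroman-4-one with C2 bonded to C8' and hemiketal C3 bonded to O7' of kaempferol (cis-fused dihydrofuran) | O=C1c2c(O)cc(O)cc2O[C@]2(c3ccc(O)cc3)c3c(cc(O)c4c(=O)c(O)c(-c5ccc(O)cc5)oc34)O[C@]12O | target

**Step count**

Total: 14 steps. Longest linear sequence: 11 steps (kaempferol 7 to 22, steps 4 to 14); the phloroglucinol branch (steps 1 to 3) joins at step 9.

**Steps most likely to fail, with fallbacks**

Step 12. What may go wrong: sluggish addition of the diazoalkane to the hindered, donor-deactivated ketone, or loss of nitrogen by epoxide closure in place of aryl migration. The fallback sets out from 16. Wittig methylenation of the non-enolisable ketone (Ph3PCH3Br, KOtBu, toluene, 90 °C) should give the exocyclic alkene (2S)-4,6-bis(benzyloxy)-2-[4-(benzyloxy)phenyl]-3-methylidene-2-{3,5,7-tris(benzyloxy)-2-[4-(benzyloxy)phenyl]-4-oxo-4H-chromen-8-yl}-2,3-dihydrobenzofuran F1 (same spatial arrangement at C2; only the descriptor changes). Oxidative rearrangement with the trivalent-iodine reagent PhI(OH)OTs in MeOH/CH2Cl2 at 0 °C, then dilute acid, should shift the aryl carbon onto the former methylene carbon, as known for 1-methylenebenzocycloalkenes, and return to the route at 19.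

Step 9. What may go wrong: consumption of the cation by O-alkylation only, by self-alkylation through the electron-rich ring of 6, or attack at C6' instead of C8'. The fallback sets out from 6 and 13 and replaces the intermolecular C-alkylation by delivery through the phenol oxygen. Ketalisation under kinetic control (PPTS, 4 Å MS, toluene, rt) should give the O-linked mixed ketal rac-2-{[3,5-bis(benzyloxy)-2-(4-benzyloxyphenyl)-4-oxo-4H-chromen-7-yl]oxy}-4,6-bis(benzyloxy)-2-[4-(benzyloxy)phenyl]benzofuran-3(2H)-one F2. Sc(OTf)3 (10 mol %) in CH2Cl2 at −40 to 0 °C should then effect a Fries-type 1,3 O-to-C shift within the ion pair, as in aryl C-glycoside synthesis, placing the carbon ortho to the oxygen it leaves and rejoining the route at 14.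

Step 14. What may go wrong: hydrogenation of the C3 carbonyl of the 1,2-dione, or slow cleavage of the hindered 7'-benzyl ether, before the hemiketal has closed. The fallback sets out from 15 and changes the protecting-group plan so that the hemiketal exists before hydrogenolysis.
- Silylation (TBSOTf, 2,6-lutidine, CH2Cl2) in place of benzylation should give the (2R)-7'-O-tert-butyldimethylsilyl benzofuranone F3.
- Ring expansion as in step 12 should give, via the 4-trimethylsilyl ketone F4, the 7'-O-silyl chroman-3-one F5.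
- SeO2 as in step 13 should give the 7'-O-silyl chromane-3,4-dione F6.
- HF·pyridine in THF should free the phenol of the hexabenzyl dione F7, which should close at once to the cis-fused hexabenzyl hemiketal F8.
- H2, Pd/C then only has to remove six unhindered benzyl ethers from a compound without a C3 ketone and returns to the route at 22.

**Further compounds**

F1 | step 12 | (2S)-4,6-bis(benzyloxy)-2-[4-(benzyloxy)phenyl]-3-methylidene-2-{3,5,7-tris(benzyloxy)-2-[4-(benzyloxy)phenyl]-4-oxo-4H-chromen-8-yl}-2,3-dihydrobenzofuran | C=C1c2c(OCc6ccccc6)cc(OCc6ccccc6)cc2O[C@]1(c3ccc(OCc6ccccc6)cc3)c3c(OCc6ccccc6)cc(OCc6ccccc6)c4c(=O)c(OCc6ccccc6)c(-c5ccc(OCc6ccccc6)cc5)oc34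
F2 | step 9 | rac-2-{[3,5-bis(benzyloxy)-2-(4-benzyloxyphenyl)-4-oxo-4H-chromen-7-yl]oxy}-4,6-bis(benzyloxy)-2-[4-(benzyloxy)phenyl]benzofuran-3(2H)-one | O=C1c2c(OCc6ccccc6)cc(OCc6ccccc6)cc2OC1(c3ccc(OCc6ccccc6)cc3)Oc3cc(OCc6ccccc6)c4c(=O)c(OCc6ccccc6)c(-c5ccc(OCc6ccccc6)cc5)oc4c3
F3 | step 14 | (2R)-4,6-bis(benzyloxy)-2-[4-(benzyloxy)phenyl]-2-{3,5-bis(benzyloxy)-2-[4-(benzyloxy)phenyl]-7-(tert-butyldimethylsilyloxy)-4-oxo-4H-chromen-8-yl}benzofuran-3(2H)-one | O=C1c2c(OCc6ccccc6)cc(OCc6ccccc6)cc2O[C@]1(c3ccc(OCc6ccccc6)cc3)c3c(O[Si](C)(C)C(C)(C)C)cc(OCc6ccccc6)c4c(=O)c(OCc6ccccc6)c(-c5ccc(OCc6ccccc6)cc5)oc34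
F4 | step 14 | (2R)-7'-O-tert-butyldimethylsilyl 4-(trimethylsilyl)chroman-3-one (silyl analogue of 18, not isolated) | O=C1C([Si](C)(C)C)c2c(OCc6ccccc6)cc(OCc6ccccc6)cc2O[C@]1(c3ccc(OCc6ccccc6)cc3)c3c(O[Si](C)(C)C(C)(C)C)cc(OCc6ccccc6)c4c(=O)c(OCc6ccccc6)c(-c5ccc(OCc6ccccc6)cc5)oc34
F5 | step 14 | (2R)-5,7-bis(benzyloxy)-2-[4-(benzyloxy)phenyl]-2-{3,5-bis(benzyloxy)-2-[4-(benzyloxy)phenyl]-7-(tert-butyldimethylsilyloxy)-4-oxo-4H-chromen-8-yl}chroman-3-one | O=C1Cc2c(OCc6ccccc6)cc(OCc6ccccc6)cc2O[C@]1(c3ccc(OCc6ccccc6)cc3)c3c(O[Si](C)(C)C(C)(C)C)cc(OCc6ccccc6)c4c(=O)c(OCc6ccccc6)c(-c5ccc(OCc6ccccc6)cc5)oc34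
F6 | step 14 | (2R)-5,7-bis(benzyloxy)-2-[4-(benzyloxy)phenyl]-2-{3,5-bis(benzyloxy)-2-[4-(benzyloxy)phenyl]-7-(tert-butyldimethylsilyloxy)-4-oxo-4H-chromen-8-yl}chromane-3,4-dione | O=C1C(=O)c2c(OCc6ccccc6)cc(OCc6ccccc6)cc2O[C@]1(c3ccc(OCc6ccccc6)cc3)c3c(O[Si](C)(C)C(C)(C)C)cc(OCc6ccccc6)c4c(=O)c(OCc6ccccc6)c(-c5ccc(OCc6ccccc6)cc5)oc34
F7 | step 14 | (2R)-5,7-bis(benzyloxy)-2-[4-(benzyloxy)phenyl]-2-{3,5-bis(benzyloxy)-2-[4-(benzyloxy)phenyl]-7-hydroxy-4-oxo-4H-chromen-8-yl}chromane-3,4-dione (not isolated) | O=C1C(=O)c2c(OCc6ccccc6)cc(OCc6ccccc6)cc2O[C@]1(c3ccc(OCc6ccccc6)cc3)c3c(O)cc(OCc6ccccc6)c4c(=O)c(OCc6ccccc6)c(-c5ccc(OCc6ccccc6)cc5)oc34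
F8 | step 14 | (2R,3S)-hexa-O-benzyl ether of 22 (benzyl on O5, O7, O4'' of the chromanone part and on O3', O5', O4''' of the kaempferol part; hemiketal OH free) | O=C1c2c(OCc6ccccc6)cc(OCc6ccccc6)cc2O[C@]2(c3ccc(OCc6ccccc6)cc3)c3c(cc(OCc6ccccc6)c4c(=O)c(OCc6ccccc6)c(-c5ccc(OCc6ccccc6)cc5)oc34)O[C@]12O
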